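## Retrosynthetic overview

- The (R)-lactol is unmasked last, by neutral hydrogenolysis of a (1R)-1-phenylethyl acetal; the acetal carbon is fixed early on the ring B monomer by equilibrating acetalization, with the wrong epimer funnelled back through the same equilibrium.
- Key disconnection: the diaryl ether C–O bond of the seven-membered dioxepinone (ring A phenol oxygen to C-4 of ring B), made by a new aerobic copper-catalysed dehydrogenative O–H/C–H coupling of a depside.
- The depside ester C–O bond comes from a Steglich coupling of the ring A acid (two steps from atraric acid) with the 5-OH of the ring B acetal.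
- The ring B hydroxyphthalide comes from 3,5-dimethoxy-4-methylbenzaldehyde by one-pot directed ortho-lithiation/carboxylation, then BBr3.
- Ring order: the lactol (γ-lactone) ring on ring B first, the central dioxepinone ring last.

Assumption: the free hemiacetal is configurationally labile in solution (ring–chain tautomerism), so it is liberated only in the last step under neutral, aprotic, cold conditions and isolated by direct crystallization.

## Route

Step 1
Reactants: 1 methyl 2,4-dihydroxy-3,6-dimethylbenzoate (atraric acid)
Product: 2 methyl 2-hydroxy-4-methoxy-3,6-dimethylbenzoate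
Conditions: MeI (1.1 equiv), K2CO3 (1.2 equiv), acetone, reflux
Reagents that add atoms: iodomethane, CI
Why: Williamson O-methylation, in which the 2-OH is hydrogen-bonded to the ester carbonyl so that only the 4-OH is alkylated.

Step 2
Reactants: 2 methyl 2-hydroxy-4-methoxy-3,6-dimethylbenzoate
Product: 3 2-hydroxy-4-methoxy-3,6-dimethylbenzoic acid (rhizonic acid)
Conditions: KOH, DMSO–H2O (4:1), 90 °C; then cold 2 M HCl
Reagents that add atoms: potassium hydroxide, [K+].[OH-]
Why: Saponification of the hindered salicylate under forcing aqueous DMSO conditions, with cold acidification to avoid decarboxylation.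

Step 3
Reactants: 4 3,5-dimethoxy-4-methylbenzaldehyde
Product: 8 rac-3-hydroxy-5,7-dimethoxy-6-methylisobenzofuran-1(3H)-one, via lithium α-amino alkoxide 5 (not isolated), via ortho-lithiated α-amino alkoxide 6 (not isolated), via dilithium carboxylate 7 (not isolated)
Conditions: LiN(Me)CH2CH2NMe2 (1.1 equiv, from MeNHCH2CH2NMe2 + n-BuLi), THF, −20 °C; n-BuLi (3 equiv), −20 °C, 4 h; CO2 (g), −78 °C → rt; 2 M HCl
Reagents that add atoms: carbon dioxide, O=C=O
Why: Comins-type in situ aldehyde protection and directed ortho-metalation, in which the α-amino alkoxide and the neighbouring OMe together direct lithiation to C-2 (equal to C-6 by symmetry), and carboxylation followed by acid work-up frees the aldehyde, which closes onto the new carboxyl group to give the racemic lactol.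

Step 4
Reactants: 8 rac-3-hydroxy-5,7-dimethoxy-6-methylisobenzofuran-1(3H)-one
Product: 9 rac-3,5,7-trihydroxy-6-methylisobenzofuran-1(3H)-one
Conditions: BBr3 (4 equiv), CH2Cl2, −78 °C → rt; ice–water
Reagents that add atoms: none
Why: Lewis-acid cleavage of both aryl methyl ethers (the 7-OMe is chelation-assisted), with the lactol regenerated on aqueous quench and still racemic.

Step 5
Reactants: 9 rac-3,5,7-trihydroxy-6-methylisobenzofuran-1(3H)-one; 10 (R)-1-phenylethanol (3 equiv)
Product: 12 (3R)-5,7-dihydroxy-6-methyl-3-[(1R)-1-phenylethoxy]isobenzofuran-1(3H)-one, via (3S)-epimeric acetal 11 (not isolated)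
Conditions: PPTS (10 mol %), 4 Å MS, THF–toluene, 50 °C; SiO2; fractions rich in 11 returned unpurified to the same conditions (3 cycles)
Reagents that add atoms: none
Why: Acid-catalysed reversible pseudo-ester (mixed acetal) formation of the hydroxyphthalide with the chiral alcohol gives both C-3 epimers in about equal amounts, and because the (3S) epimer 11 re-ionizes to the same oxocarbenium ion under the PPTS/alcohol conditions it is funnelled into the separable (3R,1′R) acetal 12, which fixes the lactol carbon as R in a configurationally stable acetal (PPTS is too weak to ionize the auxiliary).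

Step 6
Reactants: 3 2-hydroxy-4-methoxy-3,6-dimethylbenzoic acid; 12 (3R)-5,7-dihydroxy-6-methyl-3-[(1R)-1-phenylethoxy]isobenzofuran-1(3H)-one
Product: 13 (3R)-7-hydroxy-6-methyl-1-oxo-3-[(1R)-1-phenylethoxy]-1,3-dihydroisobenzofuran-5-yl 2-hydroxy-4-methoxy-3,6-dimethylbenzoate
Conditions: DCC (1.1 equiv), DMAP (5 mol %), CH2Cl2, 0 °C → rt
Reagents that add atoms: none
Why: Steglich esterification at the more acidic and accessible 5-OH, whereas the 7-OH (hydrogen-bonded to the lactone carbonyl) and the chelated 2-OH of 3 stay free and the neutral conditions leave the acetal stereocentre untouched.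

Step 7
Reactants: 13 (3R)-7-hydroxy-6-methyl-1-oxo-3-[(1R)-1-phenylethoxy]-1,3-dihydroisobenzofuran-5-yl 2-hydroxy-4-methoxy-3,6-dimethylbenzoate
Product: 15 (R)-hypostictic acid O-[(1R)-1-phenylethyl] lactol acetal, via 4-aryloxycyclohexa-2,5-dienone 14 (not isolated)
Conditions: [Cu(MeCN)4]PF6 (20 mol %), N,N′-di-tert-butylethylenediamine (40 mol %), O2 (1 atm), 4 Å MS, CH2Cl2 (0.005 M), −20 °C → rt
Reagents that add atoms: none
Why: Proposed new method: an aerobic copper/diamine-catalysed intramolecular dehydrogenative O–H/C–H coupling of a depside to a depsidone; both phenols have blocked ortho positions, so the dicopper–dioxygen oxidant formed from monovalent copper, the diamine and O2 cannot ortho-oxygenate and instead oxidizes the two copper-bound phenolates to phenoxyl radicals held on one dinuclear core; the ring A oxygen radical then couples with C-4 of ring B (para to the 7-oxyl, the only hydrogen-bearing spin site within reach, closing the seven-membered ring) to give dienone 14, which tautomerizes irreversibly to the phenol, whereas couplings at methyl- or acyl-bearing carbons are reversible; the neutral aprotic medium avoids Smiles rearrangement and acetal ionization; the closest known reaction types are the Hay copper–amine–O2 para C–O coupling of 2,6-disubstituted phenols, the oxidative cyclization of 2,3′-dihydroxybenzophenones to xanthones, and the enzymatic depside-to-depsidone phenol coupling.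

Step 8
Reactants: 15 (R)-hypostictic acid O-[(1R)-1-phenylethyl] lactol acetal
Product: 16 (R)-hypostictic acid
Conditions: H2 (1 atm), 10% Pd/C, EtOAc, 0 °C; filter, concentrate cold, crystallize
Reagents that add atoms: none
Why: Hydrogenolysis of a secondary benzylic ether cleaves only the PhCH(Me)–O bond and leaves both C–O bonds at the acetal carbon untouched, so the R configuration of 15 is retained in the hemiacetal, and the neutral, cold, aprotic conditions avoid ring–chain racemization.

## Compound list

1 | methyl 2,4-dihydroxy-3,6-dimethylbenzoate (atraric acid) | COC(=O)c1c(C)cc(O)c(C)c1O | starting material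
2 | methyl 2-hydroxy-4-methoxy-3,6-dimethylbenzoate | COC(=O)c1c(C)cc(OC)c(C)c1O | intermediate
3 | 2-hydroxy-4-methoxy-3,6-dimethylbenzoic acid (rhizonic acid) | OC(=O)c1c(C)cc(OC)c(C)c1O | intermediate
4 | 3,5-dimethoxy-4-methylbenzaldehyde | COc1cc(C=O)cc(OC)c1C | starting material
5 | lithium α-amino alkoxide of 4 (adduct with LiN(Me)CH2CH2NMe2; racemic at the carbinol carbon) | COc1cc(cc(OC)c1C)C([O-])N(C)CCN(C)C.[Li+] | intermediate
6 | 2-lithio derivative of 5 (aryllithium between the amino alkoxide carbon and OMe) | COc1cc(C([O-])N(C)CCN(C)C)c([Li])c(OC)c1C.[Li+] | intermediate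
7 | dilithium carboxylate formed from 6 and CO2 (2-carboxylate of the α-amino alkoxide) | COc1cc(C([O-])N(C)CCN(C)C)c(C(=O)[O-])c(OC)c1C.[Li+].[Li+] | intermediate
8 | rac-3-hydroxy-5,7-dimethoxy-6-methylisobenzofuran-1(3H)-one | COc1cc2C(O)OC(=O)c2c(OC)c1C | intermediate
9 | rac-3,5,7-trihydroxy-6-methylisobenzofuran-1(3H)-one | Cc1c(O)cc2C(O)OC(=O)c2c1O | intermediate
10 | (R)-1-phenylethanol | C[C@@H](O)c1ccccc1 | starting material
11 | (3S)-5,7-dihydroxy-6-methyl-3-[(1R)-1-phenylethoxy]isobenzofuran-1(3H)-one (C-3 epimer of 12; equilibrates into 12 and is not isolated) | Cc1c(O)cc2[C@@H](O[C@H](C)c3ccccc3)OC(=O)c2c1O | intermediate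
12 | (3R)-5,7-dihydroxy-6-methyl-3-[(1R)-1-phenylethoxy]isobenzofuran-1(3H)-one | Cc1c(O)cc2[C@H](O[C@H](C)c3ccccc3)OC(=O)c2c1O | intermediate
13 | (3R)-7-hydroxy-6-methyl-1-oxo-3-[(1R)-1-phenylethoxy]-1,3-dihydroisobenzofuran-5-yl 2-hydroxy-4-methoxy-3,6-dimethylbenzoate (depside) | COc1cc(C)c(C(=O)Oc2cc3[C@H](O[C@H](C)c4ccccc4)OC(=O)c3c(O)c2C)c(O)c1C | intermediate
14 | dienone tautomer of 15: ring B as a 4-aryloxycyclohexa-2,5-dienone (C-4 sp3 with H and the ring A oxygen, configuration at C-4 not defined; acetal carbon R) | COc1cc(C)c2c(c1C)OC1C(=C(C)C(=O)C3=C1[C@H](O[C@H](C)c4ccccc4)OC3=O)OC2=O | intermediate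
15 | (R)-hypostictic acid O-[(1R)-1-phenylethyl] lactol acetal (the target depsidone with the lactol OH replaced by (1R)-1-phenylethoxy; acetal carbon R) | COc1cc(C)c2c(c1C)Oc1c(c(C)c(O)c3c1[C@H](O[C@H](C)c4ccccc4)OC3=O)OC2=O | intermediate
16 | (R)-hypostictic acid (depsidone: ring A with OMe and two Me; ring B with Me, OH and a fused γ-lactone carrying the (R)-hemiacetal OH) | COc1cc(C)c2c(c1C)Oc1c(c(C)c(O)c3c1[C@H](O)OC3=O)OC2=O | target

## Step count and risks

Total steps: 8. Longest linear sequence: 6 (steps 3, 4, 5, 6, 7, 8).

Three steps most likely to fail: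

**Step 7 (proposed new coupling).** The electron-poor, hydrogen-bonded phenols may resist oxidation, intermolecular coupling at the free para position of ring A may compete, or the product phenol may be over-oxidized. The fallback uses known chemistry, electrophilic bromination followed by an Ullmann diaryl ether coupling. It sets out from compound 12. NBS (1.0 equiv, MeCN, −10 °C) brominates the only free ring position to give (3R)-4-bromo-5,7-dihydroxy-6-methyl-3-[(1R)-1-phenylethoxy]isobenzofuran-1(3H)-one F1. Steglich esterification of its 5-OH with compound 3 gives the 4-bromo depside F2. Intramolecular Ullmann etherification (CuI 20 mol %, N,N-dimethylglycine, K3PO4, dioxane, 90 °C, high dilution) closes the ether bond, and the fallback comes back to the route at compound 15.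

**Step 8 (hydrogenolysis).** Pd may also cleave the benzylic acetal C–O bond of ring B, or the freed lactol may racemize. The fallback replaces reductive by photochemical unmasking. It sets out from compound 9. Acetalization with (R)-1-(2-nitrophenyl)ethanol as in step 5 gives (3R)-5,7-dihydroxy-6-methyl-3-[(1R)-1-(2-nitrophenyl)ethoxy]isobenzofuran-1(3H)-one F3. Esterification with compound 3 as in step 6 gives the nitro depside F4, and the copper/O2 coupling of step 7 gives the nitro depsidone acetal F5. Irradiation at 365 nm in MeCN at 0 °C cleaves the o-nitrobenzylic C–O bond of the auxiliary, with retention at the lactol carbon, and the fallback comes back to the route at compound 16.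

**Step 5 (acetalization and epimer funnelling).** The epimers may not separate, re-equilibration of 11 may be too slow under PPTS, or the auxiliary may partly racemize and erode the enantiomeric purity. The fallback moves stereocontrol to a final resolution. It sets out from compound 9. Benzyl alcohol with PPTS gives rac-3-(benzyloxy)-5,7-dihydroxy-6-methylisobenzofuran-1(3H)-one F6. Esterification with compound 3 gives the racemic benzyl acetal depside F7, and the copper/O2 coupling gives the racemic benzyl acetal depsidone F8. Hydrogenolysis (H2, Pd/C, EtOAc, 0 °C) gives racemic hypostictic acid F9, which is resolved by preparative chiral SFC on an amylose carbamate phase (CO2/EtOH, 5 °C) with immediate crystallization, and the fallback comes back to the route at compound 16.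

## Further compounds

F1 | step 7 | (3R)-4-bromo-5,7-dihydroxy-6-methyl-3-[(1R)-1-phenylethoxy]isobenzofuran-1(3H)-one | Cc1c(O)c(Br)c2[C@H](O[C@H](C)c3ccccc3)OC(=O)c2c1O
F2 | step 7 | (3R)-4-bromo-7-hydroxy-6-methyl-1-oxo-3-[(1R)-1-phenylethoxy]-1,3-dihydroisobenzofuran-5-yl 2-hydroxy-4-methoxy-3,6-dimethylbenzoate | COc1cc(C)c(C(=O)Oc2c(Br)c3[C@H](O[C@H](C)c4ccccc4)OC(=O)c3c(O)c2C)c(O)c1C
F3 | step 8 | (3R)-5,7-dihydroxy-6-methyl-3-[(1R)-1-(2-nitrophenyl)ethoxy]isobenzofuran-1(3H)-one | Cc1c(O)cc2[C@H](O[C@H](C)c3ccccc3[N+](=O)[O-])OC(=O)c2c1O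
F4 | step 8 | (3R)-7-hydroxy-6-methyl-3-[(1R)-1-(2-nitrophenyl)ethoxy]-1-oxo-1,3-dihydroisobenzofuran-5-yl 2-hydroxy-4-methoxy-3,6-dimethylbenzoate | COc1cc(C)c(C(=O)Oc2cc3[C@H](O[C@H](C)c4ccccc4[N+](=O)[O-])OC(=O)c3c(O)c2C)c(O)c1C
F5 | step 8 | (R)-hypostictic acid O-[(1R)-1-(2-nitrophenyl)ethyl] lactol acetal | COc1cc(C)c2c(c1C)Oc1c(c(C)c(O)c3c1[C@H](O[C@H](C)c4ccccc4[N+](=O)[O-])OC3=O)OC2=O
F6 | step 5 | rac-3-(benzyloxy)-5,7-dihydroxy-6-methylisobenzofuran-1(3H)-one | Cc1c(O)cc2C(OCc3ccccc3)OC(=O)c2c1O
F7 | step 5 | rac-3-(benzyloxy)-7-hydroxy-6-methyl-1-oxo-1,3-dihydroisobenzofuran-5-yl 2-hydroxy-4-methoxy-3,6-dimethylbenzoate | COc1cc(C)c(C(=O)Oc2cc3C(OCc4ccccc4)OC(=O)c3c(O)c2C)c(O)c1C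
F8 | step 5 | rac-hypostictic acid O-benzyl lactol acetal | COc1cc(C)c2c(c1C)Oc1c(c(C)c(O)c3c1C(OCc4ccccc4)OC3=O)OC2=O
F9 | step 5 | rac-hypostictic acid | COc1cc(C)c2c(c1C)Oc1c(c(C)c(O)c3c1C(O)OC3=O)OC2=O
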